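**Retrosynthetic overview**
1. Target 24 ⇐ 23: the ring B diosphenol is made last, by oxidation of an α-ketol, so the acidic enol never meets the cobalt catalyst.
2. 23 ⇐ 17 + 22: the key bond is the ester C3–O bond, formed by trans-diaxial opening of a 2α,3α-epoxide with the dienoic acid; this inverts C3 and keeps the C2–O bond.
3. 17 ⇐ 13: one pot makes the C7–O bond (Rubottom) and the oxirane (third ring, opened again in step 7).
4. 13 ⇐ 9 ⇐ 6 ⇐ 1 + 2: ring A is the carvone ring; ring B is closed first by cuprate addition and Robinson annulation (sets C4 and C5); isopropenyl → acetate (Criegee) → elimination and kinetic deconjugation place the C2=C3 alkene.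
5. 22 ⇐ 18 + 19: oxidation, Horner–Wadsworth–Emmons olefination, saponification.

Assumption: names from 16 onward use eremophilane-type core locants (ring A = C1 to C5 and C10, ring B = C5 to C10, methyls on C4 and C5, α = face opposite these methyls), and the catalyst enantiomer matched to epoxide 17 in step 7 is taken as (S,S), to be confirmed against (R,R) in the first run.

**Step 1**
Reactants: 1 (S)-(+)-carvone; 2 3-(trimethylsilyl)but-3-en-2-one
Product: 6 (4aR,5S,7S)-4a,5-dimethyl-7-(prop-1-en-2-yl)-4,4a,5,6,7,8-hexahydronaphthalen-2(3H)-one, via lithium enolate 3 (not isolated), via silyl diketone 4 (not isolated), via diketone 5 (not isolated)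
Conditions: Me2CuLi (1.3 equiv), Et2O, −20 °C; 2 (1.3 equiv), THF, −78 → −20 °C; then KOH, MeOH–H2O, 65 °C
Reagents that add atoms: lithium dimethylcuprate, [Li+].C[Cu-]C
Why: Conjugate addition–Robinson annulation (α-silyl vinyl ketone variant): the cuprate adds axially, anti to the isopropenyl group (sets the C4 methyl), the regiodefined enolate 3 adds to 2 on the face opposite that new methyl (sets the cis-vicinal quaternary C5), and KOH removes silicon and closes ring B by aldol condensation.

**Step 2**
Reactants: 6 (4aR,5S,7S)-4a,5-dimethyl-7-(prop-1-en-2-yl)-4,4a,5,6,7,8-hexahydronaphthalen-2(3H)-one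
Product: 9 (4aR,5S,7S)-7-acetoxy-4a,5-dimethyl-4,4a,5,6,7,8-hexahydronaphthalen-2(3H)-one, via methoxy hydroperoxide 7 (not isolated), via acetyl perester 8 (not isolated)
Conditions: O3, CH2Cl2–MeOH (5:1), NaHCO3, −78 °C; then Ac2O, Et3N, DMAP (cat.), 0 → 40 °C
Reagents that add atoms: ozone, [O-][O+]=O; methanol, CO
Why: Ozonolysis–Criegee rearrangement: ozone takes the electron-rich 1,1-disubstituted alkene and not the enone, methanol traps the carbonyl oxide as 7, and acetylation makes the ring carbon migrate from carbon to oxygen with retention, which forms the C2–O bond and turns the former stereocontrol element into a leaving group.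

**Step 3**
Reactants: 9 (4aR,5S,7S)-7-acetoxy-4a,5-dimethyl-4,4a,5,6,7,8-hexahydronaphthalen-2(3H)-one
Product: 13 (4aR,5S)-4a,5-dimethyl-4,4a,5,8-tetrahydronaphthalen-2(3H)-one, via dienone 10 (not isolated), via potassium trienolate 11 (not isolated), via deconjugated dienone 12 (not isolated)
Conditions: KOtBu (4 equiv), t-BuOH–THF, 0 → 23 °C; inverse quench into AcOH–H2O–THF, −20 °C; then DABCO (0.2 equiv), CH2Cl2, 0 °C
Reagents that add atoms: none
Why: E1cB elimination then kinetic deconjugation: tert-butoxide removes the vinylogous C1 proton and expels acetate to give 10, excess base converts 10 into the fully conjugated trienolate 11, kinetic protonation at the α-carbon gives 12, and mild amine base then brings only the β,γ-bond into conjugation (γ-protonation at C1), the behaviour known from steroidal 5,7-dien-3-ones that stop at the 4,7-dienone, so that the isolated C2=C3 alkene of 13 results with C4 and C5 untouched.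

**Step 4**
Reactants: 13 (4aR,5S)-4a,5-dimethyl-4,4a,5,8-tetrahydronaphthalen-2(3H)-one
Product: 17 2α,3α-epoxy-7α-hydroxy-11,12,13-trinoreremophil-9-en-8-one (4β,5β-dimethyl; 2R,3S,4R,5R,7R), via lithium dienolate 14 (not isolated), via silyl dienol ether 15 (not isolated), via silyloxy epoxy ketone 16 (not isolated)
Conditions: LiN(i-Pr)2 (1.15 equiv), Me3SiCl, THF, −78 °C; DMDO (2.3 equiv), acetone–CH2Cl2, −40 → 0 °C; aq. citric acid, THF
Reagents that add atoms: dimethyldioxirane, CC1(C)OO1
Why: Kinetic α′-deprotonation and silylation give the cross-conjugated 2-silyloxy diene 15, which DMDO oxidises at the enol ether (Rubottom oxidation, C7–O bond) and at the isolated cis-alkene from the face opposite the two β-methyls (2α,3α-epoxide), while the electron-poor enone alkene is left; the C7 configuration is of no consequence because C7 becomes sp2 in step 8.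

**Step 5**
Reactants: 18 (S)-2-methylbutan-1-ol; 19 triethyl 4-phosphonocrotonate
Product: 21 ethyl (2E,4E,6S)-6-methylocta-2,4-dienoate, via aldehyde 20 (not isolated)
Conditions: TEMPO (cat.), PhI(OAc)2, CH2Cl2, 0 °C; solution added to 19/LiN(SiMe3)2, THF, −78 → 0 °C
Reagents that add atoms: none
Why: Oxoammonium (TEMPO) oxidation gives the α-branched aldehyde without epimerisation and the Horner–Wadsworth–Emmons reaction with the preformed lithium phosphonate at low temperature builds the (2E,4E)-diene, the (S) centre coming unchanged from 18.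

**Step 6**
Reactants: 21 ethyl (2E,4E,6S)-6-methylocta-2,4-dienoate
Product: 22 (2E,4E,6S)-6-methylocta-2,4-dienoic acid
Conditions: LiOH, THF–H2O, 23 °C; then 1 M HCl
Reagents that add atoms: lithium hydroxide, [Li+].[OH-]
Why: Saponification of the ethyl ester; the remote C6 stereocentre is not acidic under LiOH.

**Step 7**
Reactants: 17 2α,3α-epoxy-7α-hydroxy-11,12,13-trinoreremophil-9-en-8-one; 22 (2E,4E,6S)-6-methylocta-2,4-dienoic acid
Product: 23 2α,7α-dihydroxy-8-oxo-11,12,13-trinoreremophil-9-en-3β-yl (2E,4E,6S)-6-methylocta-2,4-dienoate (2R,3R,4R,5R,7R)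
Conditions: 22 (1.2 equiv), (S,S)-Co(salen) C36H52CoN2O2 (5 mol %, divalent cobalt, oxidised by air in the flask to the trivalent cobalt carboxylate), i-Pr2NEt (1.0 equiv), t-BuOMe, 4 → 23 °C, 48 h
Reagents that add atoms: none
Why: Proposed new method: catalyst-controlled regioselective carboxylysis of a non-meso ring-fused cis-epoxide, in which one trivalent cobalt salen centre activates the epoxide oxygen as a Lewis acid while a second delivers its bound dienoate to the backside of C3; C3 is the trans-diaxial (Fürst–Plattner) position in the steroid-like half-chair with the C5 methyl axial and is also the epoxide carbon picked by the matched catalyst enantiomer, so substrate and catalyst bias reinforce each other, C3 is inverted to the 3β-ester and the 2α-hydroxyl is retained; the closest known reaction type is the cobalt–salen-catalysed enantioselective opening of meso-epoxides by benzoic acid (and the related hydrolytic kinetic resolution), which has not been shown on an enantiopure, doubly β-branched fused epoxide or with a polyunsaturated acid.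

**Step 8**
Reactants: 23 2α,7α-dihydroxy-8-oxo-11,12,13-trinoreremophil-9-en-3β-yl (2E,4E,6S)-6-methylocta-2,4-dienoate
Product: 24 Septeremophilane G
Conditions: Cu(OAc)2 (2.2 equiv), MeOH–H2O (9:1), 23 → 40 °C, argon
Reagents that add atoms: none
Why: Cu(OAc)2 oxidises an α-hydroxy ketone through its enediol but leaves the isolated C2 alcohol, the ester and the diene alone, and the 7,8-dione so formed can enolise only toward C6, which gives the cross-conjugated diosphenol of the target (α-ketol to α-diketone oxidation).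

**Compound list**
1 | (S)-(+)-carvone, (5S)-2-methyl-5-(prop-1-en-2-yl)cyclohex-2-en-1-one | CC1=CC[C@@H](CC1=O)C(C)=C | starting material
2 | 3-(trimethylsilyl)but-3-en-2-one | CC(=O)C(=C)[Si](C)(C)C | starting material
3 | lithium (3S,5S)-2,3-dimethyl-5-(prop-1-en-2-yl)cyclohex-1-en-1-olate | [Li+].C1[C@H](C(C)=C)CC([O-])=C(C)[C@H]1C | intermediate
4 | (2R,3S,5S)-2,3-dimethyl-2-[3-oxo-2-(trimethylsilyl)butyl]-5-(prop-1-en-2-yl)cyclohexan-1-one (epimers at the silylated carbon; formed as its lithium enolate) | C1[C@H](C(C)=C)CC(=O)[C@](C)(CC(C(C)=O)[Si](C)(C)C)[C@H]1C | intermediate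
5 | (2R,3S,5S)-2,3-dimethyl-2-(3-oxobutyl)-5-(prop-1-en-2-yl)cyclohexan-1-one | C1[C@H](C(C)=C)CC(=O)[C@](C)(CCC(C)=O)[C@H]1C | intermediate
6 | (4aR,5S,7S)-4a,5-dimethyl-7-(prop-1-en-2-yl)-4,4a,5,6,7,8-hexahydronaphthalen-2(3H)-one | C1[C@H](C(C)=C)CC2=CC(=O)CC[C@]2(C)[C@H]1C | intermediate
7 | (4aR,5S,7S)-7-(1-hydroperoxy-1-methoxyethyl)-4a,5-dimethyl-4,4a,5,6,7,8-hexahydronaphthalen-2(3H)-one (epimers at the peroxy carbon) | C1[C@H](C(C)(OC)OO)CC2=CC(=O)CC[C@]2(C)[C@H]1C | intermediate
8 | (4aR,5S,7S)-7-[1-(acetylperoxy)-1-methoxyethyl]-4a,5-dimethyl-4,4a,5,6,7,8-hexahydronaphthalen-2(3H)-one | C1[C@H](C(C)(OC)OOC(C)=O)CC2=CC(=O)CC[C@]2(C)[C@H]1C | intermediate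
9 | (4aR,5S,7S)-7-acetoxy-4a,5-dimethyl-4,4a,5,6,7,8-hexahydronaphthalen-2(3H)-one | C1[C@H](OC(C)=O)CC2=CC(=O)CC[C@]2(C)[C@H]1C | intermediate
10 | (4aR,5S)-4a,5-dimethyl-4,4a,5,6-tetrahydronaphthalen-2(3H)-one | C1C=CC2=CC(=O)CC[C@]2(C)[C@H]1C | intermediate
11 | potassium (4aR,5S)-4a,5-dimethyl-3,4,4a,5-tetrahydronaphthalen-2-olate | [K+].C1=CC=C2C=C([O-])CC[C@]2(C)[C@H]1C | intermediate
12 | (4aR,5S)-4a,5-dimethyl-3,4,4a,5-tetrahydronaphthalen-2(1H)-one | C1=CC=C2CC(=O)CC[C@]2(C)[C@H]1C | intermediate
13 | (4aR,5S)-4a,5-dimethyl-4,4a,5,8-tetrahydronaphthalen-2(3H)-one | C1=CCC2=CC(=O)CC[C@]2(C)[C@H]1C | intermediate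
14 | lithium (4aR,5S)-4a,5-dimethyl-4,4a,5,8-tetrahydronaphthalen-2-olate | [Li+].C1=CCC2=CC([O-])=CC[C@]2(C)[C@H]1C | intermediate
15 | trimethyl{[(4aR,5S)-4a,5-dimethyl-4,4a,5,8-tetrahydronaphthalen-2-yl]oxy}silane | C1=CCC2=CC(O[Si](C)(C)C)=CC[C@]2(C)[C@H]1C | intermediate
16 | 2α,3α-epoxy-7α-(trimethylsilyloxy)-11,12,13-trinoreremophil-9-en-8-one (2R,3S,4R,5R,7R) | [C@@H]12O[C@@H]1CC3=CC(=O)[C@H](O[Si](C)(C)C)C[C@]3(C)[C@H]2C | intermediate
17 | 2α,3α-epoxy-7α-hydroxy-11,12,13-trinoreremophil-9-en-8-one (2R,3S,4R,5R,7R; any C7 epimer is carried along) | [C@@H]12O[C@@H]1CC3=CC(=O)[C@H](O)C[C@]3(C)[C@H]2C | intermediate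
18 | (S)-2-methylbutan-1-ol | CC[C@H](C)CO | starting material
19 | triethyl 4-phosphonocrotonate, ethyl (E)-4-(diethoxyphosphoryl)but-2-enoate | CCOC(=O)/C=C/CP(=O)(OCC)OCC | starting material
20 | (S)-2-methylbutanal | CC[C@H](C)C=O | intermediate
21 | ethyl (2E,4E,6S)-6-methylocta-2,4-dienoate | CC[C@H](C)/C=C/C=C/C(=O)OCC | intermediate
22 | (2E,4E,6S)-6-methylocta-2,4-dienoic acid | CC[C@H](C)/C=C/C=C/C(=O)O | intermediate
23 | 2α,7α-dihydroxy-8-oxo-11,12,13-trinoreremophil-9-en-3β-yl (2E,4E,6S)-6-methylocta-2,4-dienoate (2R,3R,4R,5R,7R) | CC[C@H](C)/C=C/C=C/C(=O)O[C@H]1[C@H](O)CC2=CC(=O)[C@H](O)C[C@]2(C)[C@H]1C | intermediate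
24 | Septeremophilane G, 2α,7-dihydroxy-8-oxo-11,12,13-trinoreremophila-6,9-dien-3β-yl (2E,4E,6S)-6-methylocta-2,4-dienoate (2R,3R,4R,5S) | CC[C@H](C)/C=C/C=C/C(=O)O[C@H]1[C@H](O)CC2=CC(=O)C(O)=C[C@]2(C)[C@H]1C | target

**Step count**
Total steps: 8. Longest linear sequence: 6 (steps 1, 2, 3, 4, 7, 8); steps 5 and 6 make the acid 22 in parallel.

**Three steps most likely to fail**

Step 7 (the proposed new step). The risk is attack at C2 through the other half-chair, or no reaction at the hindered C3. The fallback uses known chemistry only and replaces epoxide opening by SN2 displacement of a regiodefined sulfonate. It sets out from 13: the silyl dienol ether 15 is made as in step 4 but oxidised with only 1.0 equiv of DMDO at −78 °C, which touches the enol ether alone and gives the 7α-trimethylsilyloxy enone F4; citric acid work-up gives the ketol F5; OsO4 (2 mol %) and NMO in acetone–water dihydroxylate the ring A alkene from the α face to the 2α,3α,7α-triol F6; Bu2SnO in refluxing toluene gives the 2,3-O-dibutylstannylene acetal F7, which reacts with 4-nitrobenzenesulfonyl chloride only at the equatorial 3α-oxygen to give the 3α-nosylate F8; displacement with the caesium salt of 22 (C9H13CsO2, DMF, 50 °C) inverts C3 and gives 23, where the route is rejoined.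

Step 3. The risks are cleavage of the acetate by tert-butoxide before elimination, and over-isomerisation of 12 or 13 back to the conjugated dienone 10. The fallback generates 12 without strong base or kinetic protonation. It sets out from 9: DBU in toluene at 60 °C eliminates acetic acid and gives dienone 10, which is isolated; ethylene glycol and TsOH (benzene, water removal) move both double bonds out of conjugation, as with steroidal 4,6-dien-3-ones, and give the dioxolane of 12, (4a′R,5′S)-4a′,5′-dimethyl-3′,4′,4a′,5′-tetrahydro-1′H-spiro[1,3-dioxolane-2,2′-naphthalene] F1; PPTS in wet acetone at 0 °C releases the deconjugated dienone 12, where the route is rejoined and the DABCO treatment of step 3 gives 13.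

Step 4. The risks are γ-silylation at the doubly allylic C1 and over-oxidation by excess DMDO. The fallback separates the two oxidations and avoids the silyl enol ether. It sets out from 13: mCPBA with NaHCO3 in CH2Cl2 at 0 °C gives the 2α,3α-epoxy enone F2 (the enone alkene is inert to peracid); LiN(SiMe3)2 in THF at −78 °C gives its lithium dienolate F3, which is hydroxylated with 2-(phenylsulfonyl)-3-phenyloxaziridine (Davis enolate oxidation) and gives 17 after NH4Cl work-up, where the route is rejoined.

**Further compounds**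
F1 | step 3 | (4a′R,5′S)-4a′,5′-dimethyl-3′,4′,4a′,5′-tetrahydro-1′H-spiro[1,3-dioxolane-2,2′-naphthalene] | C1=CC=C2CC3(OCCO3)CC[C@]2(C)[C@H]1C
F2 | step 4 | 2α,3α-epoxy-11,12,13-trinoreremophil-9-en-8-one (2R,3S,4R,5R) | [C@@H]12O[C@@H]1CC3=CC(=O)CC[C@]3(C)[C@H]2C
F3 | step 4 | lithium 8-enolate (cross-conjugated 7,9-dien-8-olate) of F2 | [Li+].[C@@H]12O[C@@H]1CC3=CC([O-])=CC[C@]3(C)[C@H]2C
F4 | step 7 | (3R,4aR,5S)-4a,5-dimethyl-3-(trimethylsilyloxy)-4,4a,5,8-tetrahydronaphthalen-2(3H)-one | C1=CCC2=CC(=O)[C@H](O[Si](C)(C)C)C[C@]2(C)[C@H]1C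
F5 | step 7 | (3R,4aR,5S)-3-hydroxy-4a,5-dimethyl-4,4a,5,8-tetrahydronaphthalen-2(3H)-one | C1=CCC2=CC(=O)[C@H](O)C[C@]2(C)[C@H]1C
F6 | step 7 | 2α,3α,7α-trihydroxy-11,12,13-trinoreremophil-9-en-8-one | O[C@@H]1[C@H](O)CC2=CC(=O)[C@H](O)C[C@]2(C)[C@H]1C
F7 | step 7 | 2,3-O-dibutylstannylene acetal of F6 | CCCC[Sn]1(CCCC)O[C@@H]2[C@H](O1)CC3=CC(=O)[C@H](O)C[C@]3(C)[C@H]2C
F8 | step 7 | 2α,7α-dihydroxy-8-oxo-11,12,13-trinoreremophil-9-en-3α-yl 4-nitrobenzenesulfonate | O=S(=O)(O[C@@H]1[C@H](O)CC2=CC(=O)[C@H](O)C[C@]2(C)[C@H]1C)c1ccc(cc1)[N+](=O)[O-]
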